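**Plan**

- Retrosynthesis: the two oxirane C–O pairs (C1/C10 and C4/C5) are removed first, then the lactone C6–O bond, then the C12 oxidation level and the C8 ester, and last the C7–H/C8–H pair, which leads back to germacrone.
- Forward: the ten-membered carbocycle is bought with germacrone and never opened; the γ-lactone is closed on it in step 9 and the two epoxides follow in step 10.
- Enabling feature: in the (1(10)E,4E)-cyclodecadiene, C6–H is allylic to C4=C5 and lies 1,5 to the carboxyl oxygen of the C11=C13 acrylic acid (C12) held on C7, so a carboxyl radical can take that hydrogen and the oxidized allyl centre can be trapped as the five-membered 12,6-lactone.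
- Stereochemistry: C8 comes from an oxazaborolidine-controlled reduction that also selects one C7 enantiomer of a racemic ketone; C6 from the crown conformer during lactonization; C1, C10, C4 and C5 from epoxidation of the outer faces of the two E alkenes.
- Changes that strengthen the route: selenium brings the C7 hydrogen in without base, a hydroxyl-directed metalation oxidizes C12 without touching the ring alkenes, and the tiglate is placed on O8 before the key step so that C8–H is deactivated.

Key step: step 9

Remark: germacrane numbering is used (C7 bears C11–C13, O8 the tiglate, O6 the lactone oxygen); α/β refer to the usual germacranolide drawing with H-7α.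

**Step 1**
Reactants: 1 germacrone
Product: 2 rac-11-(phenylselanyl)germacra-1(10)E,4E-dien-8-one
Conditions: (PhSe)2, NaBH4, EtOH, 0 °C; then AcOH, 1, rt, dark, argon
Reagents that add atoms: diphenyl diselenide, c1ccc(cc1)[Se][Se]c1ccccc1
Why: Conjugate addition of benzeneselenol (seleno-Michael addition) to C11 of the α-alkylidene ketone under acetic acid buffering should proceed without enolization toward the acidic C9 position, so the 1(10) alkene does not migrate; C7 is protonated without control and 2 is a racemate.

**Step 2**
Reactants: 2 rac-11-(phenylselanyl)germacra-1(10)E,4E-dien-8-one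
Product: 3 (7S,8R)-11-(phenylselanyl)germacra-1(10)E,4E-dien-8-ol
Conditions: (S)-2-methyl-CBS-oxazaborolidine (0.3 equiv), catecholborane (0.55 equiv), toluene, −78 °C; then MeOH, aq. NaOH
Reagents that add atoms: none
Why: Corey–Bakshi–Shibata reduction run as a kinetic resolution: the (S)-oxazaborolidine places hydride on the carbonyl face that gives the 8R carbinol (branched C7 as the large and the C9 methylene as the small flank), and only in (7S)-2 is this also the peripheral face anti to the bulky C7 substituent, so this enantiomer should be reduced to the 7,8-cis alcohol 3 (8β-OH, H-7α) while (7R)-2 stays behind, is recovered and is racemized with DBU for re-use.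

**Step 3**
Reactants: 3 (7S,8R)-11-(phenylselanyl)germacra-1(10)E,4E-dien-8-ol
Product: 5 (7R,8R)-germacra-1(10)E,4E,11-trien-8-ol, via selenoxide 4 (not isolated)
Conditions: mCPBA (1.05 equiv), CH2Cl2, −78 °C; then i-Pr2NH, −78 → 0 °C
Reagents that add atoms: none
Why: Selenoxide syn-elimination: oxidation at selenium is far faster than epoxidation of the ring alkenes at −78 °C, and the selenoxide should eliminate below 0 °C, where the 1(10),4-diene cannot undergo Cope rearrangement, toward one of the six methyl hydrogens and not toward the single hindered C7–H, which unveils the isopropenyl group with C7 and C8 untouched; the amine traps the selenenic acid.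

**Step 4**
Reactants: 5 (7R,8R)-germacra-1(10)E,4E,11-trien-8-ol
Product: 8 (7R,8R)-germacra-1(10)E,4E,11(13)-triene-8,12-diol, via dilithio species 6 (not isolated), via cyclic boronate 7 (not isolated)
Conditions: n-BuLi (2.4 equiv), TMEDA, Et2O–hexane, 0 °C → rt; B(OMe)3, −78 → 0 °C; then NaOH, H2O2, 0 °C
Reagents that add atoms: hydrogen peroxide, OO
Why: Alkoxide-directed allylic lithiation followed by borylation and oxidation: the lithium alkoxide at O8 guides the second equivalent of n-BuLi–TMEDA to the isopropenyl methyl group (a six-membered chelate, as in the dianion of 3-methylbut-3-en-1-ol), whose primary allylic C–H bonds are kinetically more acidic than the ring positions and the methyl groups on the trisubstituted alkenes, and the symmetric allyl anion is trapped by B(OMe)3 and oxidized with retention to the primary allylic alcohol, an oxidation that electrophilic reagents such as SeO2 would direct to the ring alkenes instead.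

**Step 5**
Reactants: 8 (7R,8R)-germacra-1(10)E,4E,11(13)-triene-8,12-diol
Product: 9 (7R,8R)-12-(triethylsilyloxy)germacra-1(10)E,4E,11(13)-trien-8-ol
Conditions: Et3SiCl (1.05 equiv), imidazole, CH2Cl2, −40 °C
Reagents that add atoms: chlorotriethylsilane, CC[Si](Cl)(CC)CC
Why: Selective silylation: the primary allylic hydroxyl reacts with Et3SiCl much faster than the hindered secondary 8β-hydroxyl, which leaves O8 free for the ester.

**Step 6**
Reactants: 9 (7R,8R)-12-(triethylsilyloxy)germacra-1(10)E,4E,11(13)-trien-8-ol, 10 tiglic acid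
Product: 12 (7R,8R)-12-(triethylsilyloxy)germacra-1(10)E,4E,11(13)-trien-8-yl tiglate, via mixed anhydride 11 (not isolated)
Conditions: 10, 2,4,6-trichlorobenzoyl chloride, Et3N, THF, 0 °C → rt; then 9, DMAP, toluene, rt
Reagents that add atoms: none
Why: Yamaguchi esterification: the mixed anhydride 11 and DMAP acylate the hindered 8β-hydroxyl without touching C8, and the E geometry of the tiglate, the more stable isomer, is retained.

**Step 7**
Reactants: 12 (7R,8R)-12-(triethylsilyloxy)germacra-1(10)E,4E,11(13)-trien-8-yl tiglate
Product: 13 (7R,8R)-8-tigloyloxygermacra-1(10)E,4E,11(13)-trien-12-al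
Conditions: (COCl)2, DMSO, CH2Cl2, −78 → −30 °C; then Et3N, −78 → 0 °C
Reagents that add atoms: none
Why: Swern oxidation applied directly to a primary triethylsilyl ether: activated DMSO cleaves the unhindered primary O–Si bond and the alkoxysulfonium salt collapses to the 2-substituted acrolein, while the ester and the other alkenes are inert at low temperature.

**Step 8**
Reactants: 13 (7R,8R)-8-tigloyloxygermacra-1(10)E,4E,11(13)-trien-12-al
Product: 14 (7R,8R)-8-tigloyloxygermacra-1(10)E,4E,11(13)-trien-12-oic acid
Conditions: NaClO2, NaH2PO4, 2-methyl-2-butene, t-BuOH/H2O, 0 °C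
Reagents that add atoms: sodium chlorite, [Na+].[O-]Cl=O
Why: Pinnick oxidation: chlorous acid converts the enal into the acrylic acid without moving the 11(13) double bond or epimerizing C7, and the excess of 2-methyl-2-butene intercepts hypochlorous acid before it can reach the ring alkenes.

**Step 9**
Reactants: 14 (7R,8R)-8-tigloyloxygermacra-1(10)E,4E,11(13)-trien-12-oic acid
Product: 15 8β-tigloyloxycostunolide, (6R,7R,8R)-8-tigloyloxygermacra-1(10)E,4E,11(13)-trien-12,6-olide
Conditions: Cu(OTf)2 (2.5 equiv), Li2CO3 (2.5 equiv), MeCN, 390 nm LEDs, 0 °C, argon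
Reagents that add atoms: none
Why: Proposed new method: irradiation of the copper carboxylate formed from 14 and Cu(OTf)2 should cause ligand-to-metal charge transfer and release the C12 carboxyl radical, which sits on the sp2 carbon C11, loses CO2 only slowly and instead takes the 6α hydrogen through a six-membered transition state (1,5-hydrogen transfer); the C4–C5–C6 allyl radical is then oxidized by a second divalent copper centre and the carboxylate closes the C6–O bond. The closest known reaction type is the oxidative γ-lactonization of 2-alkylbenzoic acids to phthalides through aroyloxy-radical 1,5-hydrogen transfer and copper-mediated oxidation of the benzylic radical. The γ-lactone (O, C12, C11, C7, C6) closes by attack of the carboxylate oxygen on the C6 terminus of the allyl unit, a five-membered closure preferred over the seven-membered alternative at C4. The new stereocentre C6 is set by the crown conformation of the E,E-cyclodecadiene and the equatorial C7–C11 bond: the tethered carboxylate can reach only the outer (α) lobe at C6, which gives the trans-fused 6α,12-olide with H-6β. The step needs hydrogen abstraction at C6 in preference to addition of the oxygen radical to C4=C5 and to abstraction at C8; the 6α hydrogen is aligned with the C4=C5 π system and gauche to C11, while C8–H is deactivated toward the electrophilic oxygen radical by the tigloyloxy group. Working at 0 °C keeps Cope rearrangement and transannular cyclization of the 1(10),4-diene silent.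

**Step 10**
Reactants: 15 8β-tigloyloxycostunolide
Product: 17 CNP0311437.1, (1R,4R,5R,6S,7R,8R,10R)-1,10:4,5-diepoxy-8-tigloyloxygermacr-11(13)-en-12,6-olide, via mono-epoxide 16 (not isolated)
Conditions: dimethyldioxirane (2.5 equiv), acetone/CH2Cl2, −20 → 0 °C
Reagents that add atoms: dimethyldioxirane, CC1(C)OO1
Why: Epoxidation with a dioxirane: the two electron-rich trisubstituted ring alkenes react far faster than the tiglate and the α-methylene lactone, each E alkene of the crown conformer offers only its outer face, which gives the 1β,10α and 4α,5β oxiranes (C1, C10, C4 and C5 all R), and the neutral medium avoids acid-induced transannular cyclization of the mono-epoxide 16.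

**Compound list**

1 | germacrone, (3E,7E)-3,7-dimethyl-10-(propan-2-ylidene)cyclodeca-3,7-dien-1-one | O=C1C/C(C)=C/CC/C(C)=C/CC1=C(C)C | starting material
2 | rac-11-(phenylselanyl)germacra-1(10)E,4E-dien-8-one (C7 racemic) | CC(C)([Se]c2ccccc2)C1C/C=C(C)/CC/C=C(C)/CC1=O | intermediate
3 | (7S,8R)-11-(phenylselanyl)germacra-1(10)E,4E-dien-8-ol (8β-OH, H-7α, H-7/H-8 cis) | CC(C)([Se]c2ccccc2)[C@H]1C/C=C(C)/CC/C=C(C)/C[C@H]1O | intermediate
4 | (7S,8R)-11-(phenylseleninyl)germacra-1(10)E,4E-dien-8-ol, selenoxide of 3 (mixture at Se) | CC(C)([Se](=O)c2ccccc2)[C@H]1C/C=C(C)/CC/C=C(C)/C[C@H]1O | intermediate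
5 | (7R,8R)-germacra-1(10)E,4E,11-trien-8-ol (8β-hydroxygermacrene A, isopropenyl on C7) | CC(=C)[C@H]1C/C=C(C)/CC/C=C(C)/C[C@H]1O | intermediate
6 | lithium (7R,8R)-12-lithiogermacra-1(10)E,4E,11(13)-trien-8-olate (allyllithium drawn in its σ form) | [Li]CC(=C)[C@H]1C/C=C(C)/CC/C=C(C)/C[C@H]1O[Li] | intermediate
7 | cyclic methyl boronate of the (7R,8R)-8,12-diol (six-membered ring O8–B(OMe)–C12–C11–C7–C8, 11(13)-methylene) | COB1CC(=C)[C@H]2C/C=C(C)/CC/C=C(C)/C[C@H]2O1 | intermediate
8 | (7R,8R)-germacra-1(10)E,4E,11(13)-triene-8,12-diol | OCC(=C)[C@H]1C/C=C(C)/CC/C=C(C)/C[C@H]1O | intermediate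
9 | (7R,8R)-12-(triethylsilyloxy)germacra-1(10)E,4E,11(13)-trien-8-ol | CC[Si](CC)(CC)OCC(=C)[C@H]1C/C=C(C)/CC/C=C(C)/C[C@H]1O | intermediate
10 | tiglic acid, (E)-2-methylbut-2-enoic acid | C/C=C(\C)C(=O)O | starting material
11 | (E)-2-methylbut-2-enoic 2,4,6-trichlorobenzoic anhydride | C/C=C(\C)C(=O)OC(=O)c1c(Cl)cc(Cl)cc1Cl | intermediate
12 | (7R,8R)-12-(triethylsilyloxy)germacra-1(10)E,4E,11(13)-trien-8-yl tiglate | CC[Si](CC)(CC)OCC(=C)[C@H]1C/C=C(C)/CC/C=C(C)/C[C@H]1OC(=O)/C(C)=C/C | intermediate
13 | (7R,8R)-8-tigloyloxygermacra-1(10)E,4E,11(13)-trien-12-al | O=CC(=C)[C@H]1C/C=C(C)/CC/C=C(C)/C[C@H]1OC(=O)/C(C)=C/C | intermediate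
14 | (7R,8R)-8-tigloyloxygermacra-1(10)E,4E,11(13)-trien-12-oic acid (8β-tigloyloxygermacrene A acid) | OC(=O)C(=C)[C@H]1C/C=C(C)/CC/C=C(C)/C[C@H]1OC(=O)/C(C)=C/C | intermediate
15 | 8β-tigloyloxycostunolide, (6R,7R,8R)-8-tigloyloxygermacra-1(10)E,4E,11(13)-trien-12,6-olide (H-6β, H-7α, trans-fused lactone) | C1/C(C)=C/CC/C(C)=C/[C@H]2OC(=O)C(=C)[C@@H]2[C@@H]1OC(=O)/C(C)=C/C | intermediate
16 | (1R,6R,7R,8R,10R)-1β,10α-epoxy-8β-tigloyloxygermacra-4E,11(13)-dien-12,6α-olide | C1[C@@]3(C)O[C@@H]3CC/C(C)=C/[C@H]2OC(=O)C(=C)[C@@H]2[C@@H]1OC(=O)/C(C)=C/C | intermediate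
17 | CNP0311437.1, (1R,4R,5R,6S,7R,8R,10R)-1β,10α:4α,5β-diepoxy-8β-tigloyloxygermacr-11(13)-en-12,6α-olide | C=C1C(=O)O[C@H]2[C@H]1[C@H](OC(=O)/C(C)=C/C)C[C@@]1(C)O[C@@H]1CC[C@@]1(C)O[C@H]21 | target

**Count and risks**

Total step count: 10. Longest linear sequence: 10 steps, from germacrone 1 to 17; tiglic acid 10 enters in step 6.

Steps most likely to fail:

Step 9. The carboxyl radical may add to the C4=C5 double bond to give a δ-lactone, lose CO2, or the allyl radical may cyclize across the ring before it is oxidized. The fallback closes the lactone by known enzymatic chemistry and sets out from diol 8. MnO2 in CH2Cl2 oxidizes the allylic alcohol and then the lactol to the cis-fused (7R,8R)-germacra-1(10)E,4E,11(13)-trien-12,8β-olide F1. LiOH in aqueous THF opens it to lithium (7R,8R)-8-hydroxygermacra-1(10)E,4E,11(13)-trien-12-oate F2. Incubation of F2 at pH 7.5 with recombinant yeast microsomes containing the eupatolide synthase of sunflower (cytochrome P450 CYP71DD6), its reductase, NADPH and air hydroxylates C6 from the α face to (6R,7R,8R)-6,8-dihydroxygermacra-1(10)E,4E,11(13)-trien-12-oic acid F3. F3 lactonizes onto O6, as in the biosynthesis, to eupatolide F4. Yamaguchi esterification of F4 with tiglic acid 10 (through 11) comes back to the route at 15.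

Step 4. Deprotonation at the ring allylic positions or at C7 may compete with lithiation of the isopropenyl methyl group, or the dianion may decompose on warming. The fallback oxidizes C12 without a carbanion and sets out from 5. Hydroxyl-directed epoxidation with VO(acac)2 and t-BuOOH (CH2Cl2, 0 °C) should deliver oxygen to the neighbouring 1,1-disubstituted alkene and give (7S,8R)-11,13-epoxygermacra-1(10)E,4E-dien-8-ol F5. Diethylaluminium 2,2,6,6-tetramethylpiperidide (from Et2AlCl and LiTMP, toluene, 0 °C) then removes a hydrogen of the C12 methyl group and opens the oxirane to the allylic alcohol, which is diol 8, where the route is rejoined.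

Step 2. The two enantiomers of 2 may be reduced at similar rates, so that the cis alcohol is formed with low enantiomeric purity. The fallback moves the resolution to the alcohol stage and sets out from 2. LiBH(s-Bu)3 (THF, −78 °C) attacks the ketone from the ring periphery and should give the racemic cis alcohol rac-(7S*,8R*)-11-(phenylselanyl)germacra-1(10)E,4E-dien-8-ol F6. Oxidation and selenoxide elimination as in step 3 give racemic (7R*,8R*)-germacra-1(10)E,4E,11-trien-8-ol F7. Acylation with vinyl acetate and Burkholderia cepacia lipase (t-BuOMe, 30 °C) is expected, by the usual preference of lipases for secondary alcohols, to acetylate the 8R enantiomer to (7R,8R)-germacra-1(10)E,4E,11-trien-8-yl acetate F8. F8 is separated from the unreacted enantiomer and cleaved with K2CO3 in MeOH to 5, where the route continues.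

**Further compounds**

F1 | step 9 | (7R,8R)-germacra-1(10)E,4E,11(13)-trien-12,8β-olide (cis-fused) | C=C1C(=O)O[C@@H]2C/C(C)=C/CC/C(C)=C/C[C@H]12
F2 | step 9 | lithium (7R,8R)-8-hydroxygermacra-1(10)E,4E,11(13)-trien-12-oate | [Li+].[O-]C(=O)C(=C)[C@H]1C/C=C(C)/CC/C=C(C)/C[C@H]1O
F3 | step 9 | (6R,7R,8R)-6,8-dihydroxygermacra-1(10)E,4E,11(13)-trien-12-oic acid (6α,8β-diol) | OC(=O)C(=C)[C@H]1[C@H](O)/C=C(C)/CC/C=C(C)/C[C@H]1O
F4 | step 9 | eupatolide, (6R,7R,8R)-8-hydroxygermacra-1(10)E,4E,11(13)-trien-12,6-olide | C1/C(C)=C/CC/C(C)=C/[C@H]2OC(=O)C(=C)[C@@H]2[C@@H]1O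
F5 | step 4 | (7S,8R)-11,13-epoxygermacra-1(10)E,4E-dien-8-ol (C11 not assigned) | CC1(CO1)[C@H]2C/C=C(C)/CC/C=C(C)/C[C@H]2O
F6 | step 2 | rac-(7S*,8R*)-11-(phenylselanyl)germacra-1(10)E,4E-dien-8-ol (racemate, one enantiomer drawn) | CC(C)([Se]c2ccccc2)[C@H]1C/C=C(C)/CC/C=C(C)/C[C@H]1O
F7 | step 2 | rac-(7R*,8R*)-germacra-1(10)E,4E,11-trien-8-ol (racemate, one enantiomer drawn) | CC(=C)[C@H]1C/C=C(C)/CC/C=C(C)/C[C@H]1O
F8 | step 2 | (7R,8R)-germacra-1(10)E,4E,11-trien-8-yl acetate | CC(=C)[C@H]1C/C=C(C)/CC/C=C(C)/C[C@H]1OC(C)=O
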